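Ring B of the flavone is a resorcinol monomethyl ether. Counted from C1', the carbon bonded to C2 of ring C, the methoxy group sits at C2' and the hydroxyl at C4'. This 1,3-dioxygenation is the imprint of a 1,1-dimethoxy-3-silyloxybutadiene, so ring B is disconnected at C1'–C2' and C5'–C6' to that diene and a terminal alkyne on C2. One Diels–Alder/methanol-loss operation builds the whole arene with both oxygens correctly placed and differentiated. The precursor is a fully decorated 2-ethynylchromone (5-OMOM, 7-OMe, 8-prenyl). It is made from a chromone-2-carboxylate whose prenyl group is delivered to C8 by a para-Claisen–Cope shift from O5.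

Key step: step 10

Remarks on the chemistry
- Assumption: 1, 2, 5, 15 and 16 are bought. The target has no stereocentre, and the only stereocentres on the way (C6 of 7, C8 of 8) are transient and racemic.
- The hot-acid chromone closure comes before the prenyl and MOM groups exist. A 5-OMOM group would not survive it, and two free ortho hydroxyls next to a prenyl group would blur 6- against 8-prenyl regiochemistry.
- The aldehyde is converted to the alkyne without any alcohol or carbonate base. The product is a vinylogous ynone that adds alkoxide, and the pyrone ring opens under such conditions.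
- Aryl silyl ether 20 is moisture-sensitive and is carried crude into step 11, which removes the silyl group anyway.

Step 1
Reactants: 1 2',6'-dihydroxy-4'-methoxyacetophenone; 2 diethyl oxalate
Product: 4 ethyl 5-hydroxy-7-methoxy-4-oxo-4H-chromene-2-carboxylate, via diketo ester 3 (not isolated)
Conditions: NaOEt (4 equiv), EtOH, reflux; then conc. HCl, EtOH, reflux
Reagents that add atoms: none
Why: Claisen condensation of the methyl ketone enolate with the oxalate followed by acid cyclodehydration is the classical chromone-2-carboxylate synthesis, and the two equivalent ortho hydroxyls of 1 make the closure regiochemically unambiguous.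

Step 2
Reactants: 4 ethyl 5-hydroxy-7-methoxy-4-oxo-4H-chromene-2-carboxylate; 5 prenyl bromide
Product: 6 ethyl 7-methoxy-5-(3-methylbut-2-enyloxy)-4-oxo-4H-chromene-2-carboxylate
Conditions: K2CO3, DMF, 50 °C
Reagents that add atoms: none
Why: Williamson etherification of the only free hydroxyl, the chelated 5-OH, by an allylic bromide in a dipolar aprotic solvent is routine for 5-hydroxychromones and 5-hydroxyflavones.

Step 3
Reactants: 6 ethyl 7-methoxy-5-(3-methylbut-2-enyloxy)-4-oxo-4H-chromene-2-carboxylate
Product: 9 ethyl 5-hydroxy-7-methoxy-8-(3-methylbut-2-enyl)-4-oxo-4H-chromene-2-carboxylate, via ortho-dienone 7 (not isolated), via para-dienone 8 (not isolated)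
Conditions: Eu(fod)3 (10 mol %), PhCl, 100 °C
Reagents that add atoms: none
Why: This is the tandem aromatic Claisen–Cope (para-Claisen) rearrangement known for 5-prenyloxy flavones, isoflavones and flavanones, in which the europium Lewis acid held between O5 and the C4 carbonyl triggers the [3,3] shift to C6, the crowded 1,1-dimethylallyl dienone 7 passes the chain on to C8 by a second [3,3] shift that restores the normal prenyl connectivity, and enolisation of 8 returns the phenol.

Step 4
Reactants: 9 ethyl 5-hydroxy-7-methoxy-8-(3-methylbut-2-enyl)-4-oxo-4H-chromene-2-carboxylate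
Product: 10 ethyl 7-methoxy-5-(methoxymethoxy)-8-(3-methylbut-2-enyl)-4-oxo-4H-chromene-2-carboxylate
Conditions: NaH, MOMCl, DMF, 0 °C to rt
Reagents that add atoms: chloromethyl methyl ether (MOMCl), COCCl
Why: Standard MOM ether formation on the sodium phenoxide removes the only acidic proton, which would otherwise quench the lithiated diazo reagent of step 7 and protonate the ketene acetal of step 10.

Step 5
Reactants: 10 ethyl 7-methoxy-5-(methoxymethoxy)-8-(3-methylbut-2-enyl)-4-oxo-4H-chromene-2-carboxylate
Product: 11 2-(hydroxymethyl)-7-methoxy-5-(methoxymethoxy)-8-(3-methylbut-2-enyl)chromen-4-one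
Conditions: NaBH4, EtOH–THF, 0 °C
Reagents that add atoms: none
Why: Chemoselective borohydride reduction is known for chromone-2-carboxylates, because the ester is activated by the electron-poor pyrone carbon C2 whereas the C4 carbonyl is a donor-rich vinylogous ester that stays untouched at 0 °C.

Step 6
Reactants: 11 2-(hydroxymethyl)-7-methoxy-5-(methoxymethoxy)-8-(3-methylbut-2-enyl)chromen-4-one
Product: 12 7-methoxy-5-(methoxymethoxy)-8-(3-methylbut-2-enyl)-4-oxo-4H-chromene-2-carbaldehyde
Conditions: Dess–Martin periodinane, CH2Cl2, 0 °C to rt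
Reagents that add atoms: none
Why: Dess–Martin oxidation stops at the aldehyde under neutral, water-free conditions that leave the prenyl alkene, the MOM acetal and the pyrone alone.

Step 7
Reactants: 12 7-methoxy-5-(methoxymethoxy)-8-(3-methylbut-2-enyl)-4-oxo-4H-chromene-2-carbaldehyde
Product: 14 2-ethynyl-7-methoxy-5-(methoxymethoxy)-8-(3-methylbut-2-enyl)chromen-4-one, via diazoalkene 13 (not isolated)
Conditions: Me3SiCHN2, LiN(i-Pr)2, THF, −78 °C; then 12, −78 to 0 °C
Reagents that add atoms: trimethylsilyldiazomethane, C[Si](C)(C)C=[N+]=[N-]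
Why: In this Colvin rearrangement (the aprotic relative of the Seyferth–Gilbert homologation) the lithiated silyldiazomethane adds to the aldehyde, by far the most electrophilic carbonyl, Peterson-type loss of silanolate gives 13, and loss of N2 with a 1,2-hydrogen shift gives the terminal alkyne at low temperature with no alcohol present.

Step 8
Reactants: 15 1,1-dimethoxyethene; 16 acetyl chloride
Product: 17 4,4-dimethoxybut-3-en-2-one
Conditions: 15 (2.2 equiv), Et2O, 0 °C to reflux; distillation
Reagents that add atoms: none
Why: Acylation of a ketene acetal at its nucleophilic CH2 carbon by an acid chloride is a known route to β,β-dialkoxy enones, with the second equivalent of 15 acting as the trap for HCl.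

Step 9
Reactants: 17 4,4-dimethoxybut-3-en-2-one
Product: 18 1,1-dimethoxy-3-(trimethylsilyloxy)buta-1,3-diene
Conditions: LiN(i-Pr)2, THF, −78 °C; Me3SiCl, −78 °C to rt; non-aqueous work-up, distillation
Reagents that add atoms: chlorotrimethylsilane, C[Si](C)(C)Cl
Why: Kinetic deprotonation at the only enolisable position (the ketone CH3) followed by O-silylation is the standard silyl enol ether synthesis used for 3-silyloxybutadienes.

Step 10
Reactants: 14 2-ethynyl-7-methoxy-5-(methoxymethoxy)-8-(3-methylbut-2-enyl)chromen-4-one; 18 1,1-dimethoxy-3-(trimethylsilyloxy)buta-1,3-diene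
Product: 20 7-methoxy-5-(methoxymethoxy)-2-[2-methoxy-4-(trimethylsilyloxy)phenyl]-8-(3-methylbut-2-enyl)chromen-4-one, via cyclohexadiene ketal 19 (not isolated)
Conditions: 18 (3 equiv), PhMe, 110 °C, sealed tube, Ar; evaporation, crude 20 carried on
Reagents that add atoms: none
Why: Proposed new method: in 14 the ethynyl group ends a vinylogous ynone (HC≡C–C2=C3–C4=O), so its CH carbon is the soft electrophilic site and should bond to the CH2 terminus of 18, onto which both acetal oxygens and the silyloxy group push electron density, while the acetal-bearing diene carbon bonds to the alkyne carbon attached to C2. Ring B thus closes as a six-membered carbocycle by an intermolecular [4+2] cycloaddition that forms C5'–C6' and C1'–C2', either concerted and asynchronous or stepwise by conjugate addition and collapse of the resulting allenolate onto the dimethoxycarbenium ion, both paths leading to cyclohexa-1,4-diene ketal 19. Under the reaction conditions 19 expels methanol (OMe from C2', H from C5') and aromatises, which leaves one methoxy group at C2' and the silyl ether at C4'. The closest known reaction type is the Diels–Alder/aromatisation of 1,1-dialkoxy-3-silyloxybutadienes with propiolates and acetylenic ketones to give resorcinol monoethers, and the untested element is that here the carbonyl acts through the C2=C3 bond of a pyrone whose O1 damps the activation. No stereocentre is formed, so only regio- and chemoselectivity are required. Regiochemistry rests on the polarity match described above, and chemoselectivity on the unhindered terminal alkyne being a far better partner for a nucleophilic diene than the trisubstituted, oxygen-bearing C2=C3 bond or the electron-rich prenyl alkene, while the MOM cap on O5 removes the only proton that could destroy the ketene acetal.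

Step 11
Reactants: 20 7-methoxy-5-(methoxymethoxy)-2-[2-methoxy-4-(trimethylsilyloxy)phenyl]-8-(3-methylbut-2-enyl)chromen-4-one
Product: 21 5-hydroxy-2-(4-hydroxy-2-methoxyphenyl)-7-methoxy-8-(3-methylbut-2-enyl)chromen-4-one
Conditions: HCl (0.5 M in MeOH), 40 °C
Reagents that add atoms: none
Why: Acid-catalysed methanolysis cleaves the very labile aryl silyl ether and the carbonyl-flanked MOM acetal together, and the prenyl group is safe because it lies between the 7-OMe group and O1 and so has no neighbouring hydroxyl with which to close a chroman.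

Compound list
1 | 2',6'-dihydroxy-4'-methoxyacetophenone | CC(=O)c1c(O)cc(OC)cc1O | starting material
2 | diethyl oxalate | CCOC(=O)C(=O)OCC | starting material
3 | ethyl 4-(2,6-dihydroxy-4-methoxyphenyl)-2,4-dioxobutanoate (diketo ester, not isolated) | CCOC(=O)C(=O)CC(=O)c1c(O)cc(OC)cc1O | intermediate
4 | ethyl 5-hydroxy-7-methoxy-4-oxo-4H-chromene-2-carboxylate | CCOC(=O)c1cc(=O)c2c(O)cc(OC)cc2o1 | intermediate
5 | prenyl bromide (1-bromo-3-methylbut-2-ene) | CC(C)=CCBr | starting material
6 | ethyl 7-methoxy-5-(3-methylbut-2-enyloxy)-4-oxo-4H-chromene-2-carboxylate | CCOC(=O)c1cc(=O)c2c(OCC=C(C)C)cc(OC)cc2o1 | intermediate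
7 | ethyl 7-methoxy-6-(2-methylbut-3-en-2-yl)-4,5-dioxo-5,6-dihydro-4H-chromene-2-carboxylate (ortho-dienone, racemic, not isolated) | CCOC(=O)C1=CC(=O)C2=C(O1)C=C(OC)C(C2=O)C(C)(C)C=C | intermediate
8 | ethyl 7-methoxy-8-(3-methylbut-2-enyl)-4,5-dioxo-5,8-dihydro-4H-chromene-2-carboxylate (para-dienone, racemic, not isolated) | CCOC(=O)C1=CC(=O)C2=C(O1)C(CC=C(C)C)C(OC)=CC2=O | intermediate
9 | ethyl 5-hydroxy-7-methoxy-8-(3-methylbut-2-enyl)-4-oxo-4H-chromene-2-carboxylate | CCOC(=O)c1cc(=O)c2c(O)cc(OC)c(CC=C(C)C)c2o1 | intermediate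
10 | ethyl 7-methoxy-5-(methoxymethoxy)-8-(3-methylbut-2-enyl)-4-oxo-4H-chromene-2-carboxylate | CCOC(=O)c1cc(=O)c2c(OCOC)cc(OC)c(CC=C(C)C)c2o1 | intermediate
11 | 2-(hydroxymethyl)-7-methoxy-5-(methoxymethoxy)-8-(3-methylbut-2-enyl)chromen-4-one | OCc1cc(=O)c2c(OCOC)cc(OC)c(CC=C(C)C)c2o1 | intermediate
12 | 7-methoxy-5-(methoxymethoxy)-8-(3-methylbut-2-enyl)-4-oxo-4H-chromene-2-carbaldehyde | O=Cc1cc(=O)c2c(OCOC)cc(OC)c(CC=C(C)C)c2o1 | intermediate
13 | 2-(2-diazoethenyl)-7-methoxy-5-(methoxymethoxy)-8-(3-methylbut-2-enyl)chromen-4-one (diazoalkene, not isolated) | [N-]=[N+]=C=Cc1cc(=O)c2c(OCOC)cc(OC)c(CC=C(C)C)c2o1 | intermediate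
14 | 2-ethynyl-7-methoxy-5-(methoxymethoxy)-8-(3-methylbut-2-enyl)chromen-4-one | C#Cc1cc(=O)c2c(OCOC)cc(OC)c(CC=C(C)C)c2o1 | intermediate
15 | 1,1-dimethoxyethene | COC(=C)OC | starting material
16 | acetyl chloride | CC(=O)Cl | starting material
17 | 4,4-dimethoxybut-3-en-2-one | CC(=O)C=C(OC)OC | intermediate
18 | 1,1-dimethoxy-3-(trimethylsilyloxy)buta-1,3-diene | COC(OC)=CC(=C)O[Si](C)(C)C | intermediate
19 | 2-[6,6-dimethoxy-4-(trimethylsilyloxy)cyclohexa-1,4-dien-1-yl]-7-methoxy-5-(methoxymethoxy)-8-(3-methylbut-2-enyl)chromen-4-one (cyclohexadiene ketal, not isolated) | COC1(OC)C=C(O[Si](C)(C)C)CC=C1c1cc(=O)c2c(OCOC)cc(OC)c(CC=C(C)C)c2o1 | intermediate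
20 | 7-methoxy-5-(methoxymethoxy)-2-[2-methoxy-4-(trimethylsilyloxy)phenyl]-8-(3-methylbut-2-enyl)chromen-4-one | COc1cc(O[Si](C)(C)C)ccc1-c1cc(=O)c2c(OCOC)cc(OC)c(CC=C(C)C)c2o1 | intermediate
21 | 5-hydroxy-2-(4-hydroxy-2-methoxyphenyl)-7-methoxy-8-(3-methylbut-2-enyl)chromen-4-one | COc1cc(O)ccc1-c1cc(=O)c2c(O)cc(OC)c(CC=C(C)C)c2o1 | target

Total step count: 11
Longest linear sequence: 9 (steps 1–7, 10, 11). Steps 8 and 9 form the two-step diene branch.

Steps most likely to fail

1. Step 10.
- Risk: The cycloaddition may be too slow, because the alkyne is activated only through a donor-damped pyrone. The diene could then be lost to hydrolysis, silyl migration or attack at C2 before ring B forms. Strong Lewis acids are no remedy, since they turn chromones into benzopyrylium ions that silyl enol ethers attack at C2.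
- Fallback: Ring B is brought in ready-made, and the prenyl shift is carried out on the flavone, all by known chemistry. The fallback sets out from 1 and comes back at 21.
- Commercial 4-hydroxy-2-methoxybenzaldehyde is protected with MOMCl and i-Pr2NEt to give 2-methoxy-4-(methoxymethoxy)benzaldehyde F1.
- Claisen–Schmidt condensation of 1 with F1 (KOH, EtOH, then NaOAc, EtOH, reflux) and oxa-Michael closure should give racemic 5-hydroxy-7-methoxy-2-[2-methoxy-4-(methoxymethoxy)phenyl]chroman-4-one F2.
- I2 in pyridine at 90 °C dehydrogenates it to 5-hydroxy-7-methoxy-2-[2-methoxy-4-(methoxymethoxy)phenyl]chromen-4-one F3.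
- Compound 5 and K2CO3 in DMF give 7-methoxy-2-[2-methoxy-4-(methoxymethoxy)phenyl]-5-(3-methylbut-2-enyloxy)chromen-4-one F4.
- Eu(fod)3 in PhCl moves the chain to C8 to give 5-hydroxy-7-methoxy-2-[2-methoxy-4-(methoxymethoxy)phenyl]-8-(3-methylbut-2-enyl)chromen-4-one F5.
- HCl in MeOH removes the MOM group and gives 21.

2. Step 7.
- Risk: The lithiated diazo reagent or the silanolate it releases may attack the pyrone ring or the newly formed electrophilic alkyne instead of reacting cleanly at the aldehyde.
- Fallback: A carbanion-free olefination–elimination sequence that sets out from 12 and comes back at 14.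
- CBr4 and PPh3 in CH2Cl2 at 0 °C (the first stage of the Corey–Fuchs sequence) give 2-(2,2-dibromoethenyl)-7-methoxy-5-(methoxymethoxy)-8-(3-methylbut-2-enyl)chromen-4-one F6.
- Pd(PPh3)4-catalysed hydrogenolysis with Bu3SnH removes the less hindered bromine and gives 2-[(Z)-2-bromoethenyl]-7-methoxy-5-(methoxymethoxy)-8-(3-methylbut-2-enyl)chromen-4-one F7.
- In F7 the vinylic hydrogen next to the pyrone stands anti to bromine, so DBU in CH2Cl2 should eliminate HBr to 14.

3. Step 3.
- Risk: The first dienone may enolise before the second sigmatropic shift, which would stop the migration at C6 with an inverted chain. The Lewis acid may also ionise the allyl ether, with loss of the prenyl group.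
- Fallback: The bond to the future C8 is made at the acetophenone stage by direct C-alkylation. The fallback sets out from 1 and comes back at 10.
- Compound 1 is C-prenylated with 5 (KOH, aqueous MeOH, 0 °C to rt) to 1-[2,6-dihydroxy-4-methoxy-3-(3-methylbut-2-enyl)phenyl]ethanone F8.
- One equivalent of MOMCl with i-Pr2NEt should cap the less hindered hydroxyl, remote from the prenyl group, to give 1-[2-hydroxy-4-methoxy-6-(methoxymethoxy)-3-(3-methylbut-2-enyl)phenyl]ethanone F9.
- Claisen condensation with 2 (NaOEt, EtOH) and neutral work-up give the racemic cyclic hemiketal ethyl 2-hydroxy-7-methoxy-5-(methoxymethoxy)-8-(3-methylbut-2-enyl)-4-oxochromane-2-carboxylate F10.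
- F10 is dehydrated without acid by MsCl and Et3N in CH2Cl2 at 0 °C to 10.

Further compounds
F1 | step 10 | 2-methoxy-4-(methoxymethoxy)benzaldehyde | COCOc1ccc(C=O)c(OC)c1
F2 | step 10 | 5-hydroxy-7-methoxy-2-[2-methoxy-4-(methoxymethoxy)phenyl]chroman-4-one (racemic) | COCOc1ccc(C2CC(=O)c3c(O)cc(OC)cc3O2)c(OC)c1
F3 | step 10 | 5-hydroxy-7-methoxy-2-[2-methoxy-4-(methoxymethoxy)phenyl]chromen-4-one | COCOc1ccc(-c2cc(=O)c3c(O)cc(OC)cc3o2)c(OC)c1
F4 | step 10 | 7-methoxy-2-[2-methoxy-4-(methoxymethoxy)phenyl]-5-(3-methylbut-2-enyloxy)chromen-4-one | COCOc1ccc(-c2cc(=O)c3c(OCC=C(C)C)cc(OC)cc3o2)c(OC)c1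
F5 | step 10 | 5-hydroxy-7-methoxy-2-[2-methoxy-4-(methoxymethoxy)phenyl]-8-(3-methylbut-2-enyl)chromen-4-one | COCOc1ccc(-c2cc(=O)c3c(O)cc(OC)c(CC=C(C)C)c3o2)c(OC)c1
F6 | step 7 | 2-(2,2-dibromoethenyl)-7-methoxy-5-(methoxymethoxy)-8-(3-methylbut-2-enyl)chromen-4-one | BrC(Br)=Cc1cc(=O)c2c(OCOC)cc(OC)c(CC=C(C)C)c2o1
F7 | step 7 | 2-[(Z)-2-bromoethenyl]-7-methoxy-5-(methoxymethoxy)-8-(3-methylbut-2-enyl)chromen-4-one | Br/C=C\c1cc(=O)c2c(OCOC)cc(OC)c(CC=C(C)C)c2o1
F8 | step 3 | 1-[2,6-dihydroxy-4-methoxy-3-(3-methylbut-2-enyl)phenyl]ethanone | CC(=O)c1c(O)cc(OC)c(CC=C(C)C)c1O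
F9 | step 3 | 1-[2-hydroxy-4-methoxy-6-(methoxymethoxy)-3-(3-methylbut-2-enyl)phenyl]ethanone | CC(=O)c1c(OCOC)cc(OC)c(CC=C(C)C)c1O
F10 | step 3 | ethyl 2-hydroxy-7-methoxy-5-(methoxymethoxy)-8-(3-methylbut-2-enyl)-4-oxochromane-2-carboxylate (racemic) | CCOC(=O)C1(O)CC(=O)c2c(OCOC)cc(OC)c(CC=C(C)C)c2O1
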